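**Retrosynthetic overview**
- The last operation closes both oxygen heterocycles under acid. The pyranone ring is cut in the Pechmann sense (C4–C4a and O1–C2) into 5-methoxyresorcinol and an α-formyl arylacetate. The dihydropyran ring is cut at O–CMe2 into an ortho-prenyl phenol masked as a silyl ether.
- The α-formyl arylacetate is not isolated: it forms in the same flask from the B-ring benzaldehyde and ethyl diazoacetate by an acid-catalysed 1,2-aryl shift.
- The B-ring aldehyde comes from 2,4-dihydroxybenzaldehyde by C3-prenylation, 4-O-silylation (this marks the future chroman oxygen) and 2-O-methylation.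
- Ring order: both benzene rings are bought; the pyranone ring and then the dihydropyran ring form together in the final step.

Assumption: the target has no stereocentre and no stereogenic double bond (it is achiral), so there is no enantiomer to select and no stereochemistry to set.

**Step 1**
Reactants: 1 2,4-dihydroxybenzaldehyde; 2 prenyl bromide (1-bromo-3-methylbut-2-ene)
Product: 3 2,4-dihydroxy-3-(3-methylbut-2-en-1-yl)benzaldehyde
Conditions: aq. KOH (10 %), 0 °C → rt, 24 h
Reagents that add atoms: none
Why: Phenoxide C-alkylation in water (C-prenylation of a resorcinolate) goes mainly to C3, the carbon ortho to both oxygens, so the 3-prenyl isomer is the main C-alkylation product in modest yield (expect roughly 30–40 %) with separable 5-prenyl and O-prenyl by-products; no stereocentre is formed.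

**Step 2**
Reactants: 3 2,4-dihydroxy-3-(3-methylbut-2-en-1-yl)benzaldehyde
Product: 4 4-[(tert-butyldimethylsilyl)oxy]-2-hydroxy-3-(3-methylbut-2-en-1-yl)benzaldehyde
Conditions: TBSCl (1.05 equiv), imidazole (2.2 equiv), CH2Cl2, 0 °C → rt
Reagents that add atoms: tert-butyldimethylsilyl chloride (TBSCl), CC(C)(C)[Si](C)(C)Cl
Why: Chemoselective silyl ether formation, because the 4-OH is the more acidic, non-chelated hydroxyl while the 2-OH is hydrogen-bonded to the aldehyde and flanked on both sides, so one equivalent of TBSCl caps only O4; no stereocentre.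

**Step 3**
Reactants: 4 4-[(tert-butyldimethylsilyl)oxy]-2-hydroxy-3-(3-methylbut-2-en-1-yl)benzaldehyde
Product: 5 4-[(tert-butyldimethylsilyl)oxy]-2-methoxy-3-(3-methylbut-2-en-1-yl)benzaldehyde
Conditions: MeI (10 equiv), Ag2O (1.5 equiv), 4 Å MS, MeCN, 40 °C, dark
Reagents that add atoms: methyl iodide (MeI), CI
Why: Purdie-type O-methylation with MeI/Ag2O methylates the remaining chelated phenol under neutral conditions, avoiding the carbonate or alkoxide that would strip the activated aryl silyl ether para to the aldehyde; no stereocentre.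

**Step 4**
Reactants: 5 4-[(tert-butyldimethylsilyl)oxy]-2-methoxy-3-(3-methylbut-2-en-1-yl)benzaldehyde; 6 ethyl diazoacetate; 7 5-methoxyresorcinol (5-methoxybenzene-1,3-diol)
Product: 10 7-hydroxy-5-methoxy-3-(5-methoxy-2,2-dimethylchroman-6-yl)-2H-chromen-2-one (the target), via silyl hydroxyacrylate 8 (not isolated), via prenylphenol coumarin 9 (not isolated)
Conditions: 6 (1.2 equiv), HBF4·OEt2 (10 mol %), CH2Cl2, −78 °C → rt; then 7 (1.1 equiv), CF3CO2H, TfOH (20 mol %), rt → 45 °C (one pot)
Reagents that add atoms: none
Why: Proposed new method: a one-pot merger of three acid-mediated reactions, namely (i) Brønsted-acid-catalysed addition of the diazoacetate to the aldehyde (Roskamp-type) in which the electron-rich aryl group undergoes a 1,2-shift with loss of N2 to give the 3-hydroxy-2-arylacrylate 8, (ii) Pechmann condensation in which the protonated formyl carbon of 8 is attacked by C4/C6 of 7 (para to one OH, the statistically and electronically favoured site), followed by lactonisation with the neighbouring OH, dehydration and acid desilylation to give 9 with the 5-OMe/7-OH pattern, and (iii) Markovnikov hydroalkoxylation of the prenyl group by the freed 4'-OH (six-membered closure on the tertiary cation) to give the 2,2-dimethylchroman; the closest known reaction types are the HBF4-catalysed synthesis of 3-hydroxy-2-arylacrylates from aryl aldehydes and ethyl diazoacetate, the Pechmann synthesis of 3-arylcoumarins from α-formyl arylacetates and resorcinols, and the acid-catalysed cyclisation of ortho-prenylphenols; the target is achiral, so no stereocentre is set.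

**Compound list**
1 | 2,4-dihydroxybenzaldehyde | O=Cc1ccc(O)cc1O | starting material
2 | prenyl bromide (1-bromo-3-methylbut-2-ene) | CC(C)=CCBr | starting material
3 | 2,4-dihydroxy-3-(3-methylbut-2-en-1-yl)benzaldehyde | CC(C)=CCc1c(O)ccc(C=O)c1O | intermediate
4 | 4-[(tert-butyldimethylsilyl)oxy]-2-hydroxy-3-(3-methylbut-2-en-1-yl)benzaldehyde | CC(C)=CCc1c(O[Si](C)(C)C(C)(C)C)ccc(C=O)c1O | intermediate
5 | 4-[(tert-butyldimethylsilyl)oxy]-2-methoxy-3-(3-methylbut-2-en-1-yl)benzaldehyde | CC(C)=CCc1c(O[Si](C)(C)C(C)(C)C)ccc(C=O)c1OC | intermediate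
6 | ethyl diazoacetate | CCOC(=O)C=[N+]=[N-] | starting material
7 | 5-methoxyresorcinol (5-methoxybenzene-1,3-diol) | COc1cc(O)cc(O)c1 | starting material
8 | ethyl (Z)-2-{4-[(tert-butyldimethylsilyl)oxy]-2-methoxy-3-(3-methylbut-2-en-1-yl)phenyl}-3-hydroxyprop-2-enoate (enol form of the α-formyl arylacetate) | CCOC(=O)/C(=C\O)c1ccc(O[Si](C)(C)C(C)(C)C)c(CC=C(C)C)c1OC | intermediate (not isolated)
9 | 7-hydroxy-3-[4-hydroxy-2-methoxy-3-(3-methylbut-2-en-1-yl)phenyl]-5-methoxy-2H-chromen-2-one | COc1cc(O)cc2oc(=O)c(-c3ccc(O)c(CC=C(C)C)c3OC)cc12 | intermediate (not isolated)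
10 | 7-hydroxy-5-methoxy-3-(5-methoxy-2,2-dimethylchroman-6-yl)-2H-chromen-2-one | COc1c(-c2cc3c(OC)cc(O)cc3oc2=O)ccc2c1CCC(C)(C)O2 | target

**Totals**
Total step count: 4. Longest linear sequence: 4 steps (1 → 3 → 4 → 5 → 10).

**Steps most likely to fail, with fallbacks**

Step 4 is the riskiest. The attack on 7 can also occur at C2 (between the two OH groups), which gives the 5-hydroxy-7-methoxy isomer. The three merged acid events may also interfere with each other, for example by cation capture by the electron-rich phenol. The fallback sets out from 5 and fixes the A-ring pattern with a regiodefined salicylaldehyde. Van Leusen reductive cyanation of 5 (TosMIC, t-BuOK, DME, −40 °C; then MeOH, reflux, which also removes the silyl group) gives 2-[4-hydroxy-2-methoxy-3-(3-methylbut-2-en-1-yl)phenyl]acetonitrile F1. Knoevenagel condensation of F1 with bought 2,4-dihydroxy-6-methoxybenzaldehyde (COc1cc(O)cc(O)c1C=O; t-BuOK, DMF, 100 °C), with ring closure of the phenoxide onto the nitrile, gives 3-[4-hydroxy-2-methoxy-3-(3-methylbut-2-en-1-yl)phenyl]-2-imino-5-methoxy-2H-chromen-7-ol F2. Aqueous HCl in EtOH at reflux then hydrolyses the imine to the lactone and closes the chroman, which comes back to the route at 10.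

Step 1 is the next risk, because direct C-prenylation is low-yielding and gives regioisomers. The fallback sets out from 1. O-alkylation of the 4-OH with 3-chloro-3-methylbut-1-yne (K2CO3, KI, cat. CuI, acetone) gives 2-hydroxy-4-[(2-methylbut-3-yn-2-yl)oxy]benzaldehyde F3. Lindlar semi-hydrogenation (H2, Pd/CaCO3–Pb, quinoline, EtOAc) gives 2-hydroxy-4-[(2-methylbut-3-en-2-yl)oxy]benzaldehyde F4. Aromatic Claisen rearrangement (PhNEt2, 150–180 °C) then delivers the prenyl group to C3, helped by bond fixation from the chelated 2-OH/CHO pair, which comes back to the route at 3.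

Step 3 is the third risk: the chelated, doubly flanked 2-OH methylates slowly, and the para-formyl aryl silyl ether can be lost. The fallback sets out from 1 and removes the need for a protecting group by tying O4 into the pyran ring before methylation. Condensation of 1 with 3-methylbut-2-enal (pyridine, 140 °C; Knoevenagel then oxa-6π electrocyclisation) gives 5-hydroxy-2,2-dimethyl-2H-chromene-6-carbaldehyde F5. Methylation (MeI, K2CO3, DMF) gives 5-methoxy-2,2-dimethyl-2H-chromene-6-carbaldehyde F6. Hydrogenation of the chromene double bond (H2 1 atm, Pd/C, EtOAc) gives 5-methoxy-2,2-dimethylchromane-6-carbaldehyde F7. Treating F7 with 6 and HBF4·OEt2 as in step 4 gives, in the flask, ethyl (Z)-3-hydroxy-2-(5-methoxy-2,2-dimethylchroman-6-yl)prop-2-enoate F8. Adding 7 and CF3CO2H/TfOH then effects the Pechmann condensation, which comes back to the route at 10.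

**Further compounds**
F1 | step 4 | 2-[4-hydroxy-2-methoxy-3-(3-methylbut-2-en-1-yl)phenyl]acetonitrile | COc1c(CC#N)ccc(O)c1CC=C(C)C
F2 | step 4 | 3-[4-hydroxy-2-methoxy-3-(3-methylbut-2-en-1-yl)phenyl]-2-imino-5-methoxy-2H-chromen-7-ol | COc1cc(O)cc2oc(=N)c(-c3ccc(O)c(CC=C(C)C)c3OC)cc12
F3 | step 1 | 2-hydroxy-4-[(2-methylbut-3-yn-2-yl)oxy]benzaldehyde | C#CC(C)(C)Oc1ccc(C=O)c(O)c1
F4 | step 1 | 2-hydroxy-4-[(2-methylbut-3-en-2-yl)oxy]benzaldehyde | C=CC(C)(C)Oc1ccc(C=O)c(O)c1
F5 | step 3 | 5-hydroxy-2,2-dimethyl-2H-chromene-6-carbaldehyde | CC1(C)C=Cc2c(O)c(C=O)ccc2O1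
F6 | step 3 | 5-methoxy-2,2-dimethyl-2H-chromene-6-carbaldehyde | CC1(C)C=Cc2c(OC)c(C=O)ccc2O1
F7 | step 3 | 5-methoxy-2,2-dimethylchromane-6-carbaldehyde | CC1(C)CCc2c(OC)c(C=O)ccc2O1
F8 | step 3 | ethyl (Z)-3-hydroxy-2-(5-methoxy-2,2-dimethylchroman-6-yl)prop-2-enoate | CCOC(=O)/C(=C\O)c1ccc2OC(C)(C)CCc2c1OC
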